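The violet run is this same flask under another name: the charges agree, but the readings stop at 50.0 min, and the question stands 3.00 times later, at 2.5 h.

- violet: left-handed substrate 0.10 M; right-handed substrate 0.10 M; coupling partner 0.30 M; free catalyst 10 mM; racemization catalyst 81 µM; the very flask that is asked about, followed so far
- flask: left-handed substrate 0.10 M; coupling partner 0.300 M; free catalyst 10 mM; racemization catalyst 81 µM; right-handed substrate 0.10 M; time 2.5 h

- violet (time / min: left-handed product / %, right-handed product / %): 8.00: 8.3, 3.2; 15.0: 13.9, 4.6; 25.0: 17.5, 6.4; 30.0: 18.9, 6.9; 40.0: 21.7, 8.5; 50.0: 23.6, 9.2

(readings scatter by 1 percentage point)

- free catalyst is single-handed; left-handed substrate and right-handed substrate are mirror images of each other, charged as a racemate, each of them at the stated concentration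
- the earlier runs were read with a standard deviation of 1 percentage point
- an excess is the difference of the two amounts in percent of their sum
- an excess is below zero if the other one leads

1. left-handed product and right-handed product together, in percent of the left-handed substrate and right-handed substrate charged together, at 2.5 h
2. excess of left-handed product over right-handed product in the product at 2.5 h
3. whether the exchange between left-handed substrate and right-handed substrate keeps pace with the reaction: how far the product's excess at 2.5 h gets from its value without exchange to its value with instant exchange (above 80% keeps pace, below 20% hardly takes part, else lags behind)

Each substrate makes up half of the pair, so, as long as exchange is left aside, a reading doubled is the part of that substrate's own charge consumed. Without exchange, two mirror substrates that react by the same step with the same partners keep a fixed ratio between the logarithms of what is left of each, however the catalyst runs down. At 50.0 min the violet run reads that ratio as 3.14: this is the selectivity factor, a reading that carries the scatter of 1 percentage point on each product. With instant exchange, the products would form in this ratio, which gives an excess of 51.7%.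

The logarithm for the left-handed substrate stands at 0.431 after 25.0 min and 0.639 after 50.0 min. This doubling of the time adds 0.208, less than the 0.431 gathered before it, so the violet run is slowing. Carrying that step per doubling on to 2.5 h gives 0.968. With exchange left aside, this reckoning therefore leaves 38.0% of the left-handed substrate's charge and, through the selectivity factor, 73.5% of the right-handed substrate's. That makes 44.3% of product, with an excess of 40.1% without exchange, and the excess should lie between that value and 51.7%.

The forecast gives 46% (39% to 54%), above this reckoning, and an excess of 42% (36% to 49%), and says the exchange lags behind, on the ground that “the slowing reaction gives the small racemization load time to catch up”.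

The flask gives 42.5% of product with an excess of 44.3%, and the exchange lags behind, 46% of the way from the excess without exchange to the excess with instant exchange.

    coupling partner + free catalyst + left-handed substrate → free catalyst + left-handed product (k = 930 M⁻² h⁻¹)
    coupling partner + free catalyst + right-handed substrate → free catalyst + right-handed product (k = 310 M⁻² h⁻¹)
    left-handed substrate + racemization catalyst ⇌ right-handed substrate + racemization catalyst, rate k3*[racemization catalyst]*[left-handed substrate] forward; the back reaction follows from the equilibrium constant (k = 7500 M⁻¹ h⁻¹)
    2 free catalyst → spent catalyst (k = 520 M⁻¹ h⁻¹)
    2 free catalyst ⇌ resting dimer, settled at all times (K = 61.0 M⁻¹)

At 2.50 h this flask holds 4.64% of its catalyst free and 95.1% spent. Through the selectivity factor, its 11.8% of right-handed product calls for 28.5% of left-handed product without exchange, and 30.7% stands there. The neighbour charged with 0.51 M of coupling partner holds 18.1% of right-handed product, which calls for 37.8%, and it holds 42.7% of left-handed product.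

The numbers in the tables stem from a simulated flask for an exercise; noise was put on by code.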